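## Retr​osynthetic overview

1. Target ⇒ bicyclic benzoquinone (Z)-enol 2,2,2-trichloroethyl sulfate: one zinc reduction frees both the hydroquinone and the sulfate monoester.
2. Rings A and B, C5/C9/C10 and the Δ7 alkene ⇒ one enantioselective, proton-initiated bicyclisation of the all-(E) linear polyene, folded as in the biosynthesis of the prenylated hydroquinone. Ring A closes first (C4–C5), then ring B (C9–C10); the sulfonylated enol stops the cascade.
3. Linear chain and (Z)-enol oxygen ⇒ γ-alkylation of a lithiated 2-substituted allyl silyl ether with (E,E)-farnesyl bromide (C11–C12 bond).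
4. Allyl silyl ether ⇒ Kumada coupling of a 2-bromoallyl silyl ether with an aryl-alkenyl Grignard reagent ⇐ alkyne carboalumination and benzyl coupling, which fixes the (E)-C17=C18 alkene.

Assumption: the target is drawn as the free hydrogen sulfate; the sulfate is generated as its ammonium salt and protonated in the last work-up (in practice it would be stored as a salt). Carbon labels follow terpenoid numbering: C4 gem-dimethyl, C10 angular methyl, C8 vinylic methyl, C9 side-chain carbon, C11 and C12 the two CH2, C13 the enol carbon, C17=C18 the side-chain alkene.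

## Route

Step 1
Reactants: 1 5-chloropent-1-yne; 2 2-(chloromethyl)-1,4-dimethoxybenzene
Product: 4 2-[(2E)-6-chloro-3-methylhex-2-en-1-yl]-1,4-dimethoxybenzene, via alkenylalane 3 (not isolated)
Conditions: Me3Al (2 equiv), Cp2ZrCl2 (0.2 equiv), ClCH2CH2Cl, 0 °C → rt; then 2, NiCl2(PPh3)2/n-BuLi (gives zerovalent nickel, 3 mol %), THF, rt
Reagents that add atoms: trimethylaluminium C[Al](C)C
Why: Negishi zirconium-catalysed syn-carboalumination puts methyl on the internal and aluminium on the terminal alkyne carbon, cis to each other, which fixes the (E)-trisubstituted alkene, and the alkenylalane then cross-couples with the benzylic chloride under nickel catalysis with retention.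

Step 2
Reactants: 5 2-bromoprop-2-en-1-ol
Product: 6 [(2-bromoprop-2-en-1-yl)oxy]triethylsilane
Conditions: Et3SiCl, imidazole, CH2Cl2, 0 °C
Reagents that add atoms: chlorotriethylsilane CC[Si](Cl)(CC)CC
Why: Routine silylation of a primary allylic alcohol; triethylsilyl is chosen because its allyl ether can be metalated at −78 °C without fast silyl migration to carbon and its enol ether is later cleaved by MeLi.

Step 3
Reactants: 4 2-[(2E)-6-chloro-3-methylhex-2-en-1-yl]-1,4-dimethoxybenzene; 6 [(2-bromoprop-2-en-1-yl)oxy]triethylsilane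
Product: 8 {[(6E)-8-(2,5-dimethoxyphenyl)-6-methyl-2-methylideneoct-6-en-1-yl]oxy}triethylsilane, via Grignard reagent 7 (not isolated)
Conditions: Mg, THF, 60 °C; then 6, PdCl2(dppf) (3 mol %; dppf = 1,1′-bis(diphenylphosphino)ferrocene), THF, 0 °C → rt
Reagents that add atoms: none
Why: The primary chloride gives the Grignard reagent and Kumada–Corriu coupling with the vinylic bromide joins sp3 to sp2 carbon (the wide-bite-angle diphosphine suppresses β-hydride elimination) without touching the silyl ether or the (E)-alkene.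

Step 4
Reactants: 8 {[(6E)-8-(2,5-dimethoxyphenyl)-6-methyl-2-methylideneoct-6-en-1-yl]oxy}triethylsilane; 9 (2E,6E)-farnesyl bromide
Product: 11 linear (Z)-triethylsilyl enol ether, via siloxyallyllithium 10 (not isolated)
Conditions: s-BuLi (1.05 equiv), THF, −78 °C, 10 min; HMPA; then 9, −78 → −40 °C
Reagents that add atoms: none
Why: Still-type metalation of the allyl silyl ether gives the oxygen-chelated cis-siloxyallyllithium, which is alkylated at its γ-carbon by the primary allylic bromide (homoenolate alkylation, SN2), so the new C11–C12 bond is made on the CH2 cis to oxygen and the enol ether is formed as the (Z)-isomer the target needs.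

Step 5
Reactants: 11 linear (Z)-triethylsilyl enol ether
Product: 13 linear (Z)-enol 2,2,2-trichloroethyl sulfate, via lithium enolate 12 (not isolated)
Conditions: MeLi (1.1 equiv), THF, 0 °C → rt; then −78 °C, 1,2-dimethyl-3-[(2,2,2-trichloroethoxy)sulfonyl]imidazolium triflate, → 0 °C
Reagents that add atoms: 1,2-dimethyl-3-[(2,2,2-trichloroethoxy)sulfonyl]imidazolium trifluoromethanesulfonate Cc1n(C)cc[n+]1S(=O)(=O)OCC(Cl)(Cl)Cl.[O-]S(=O)(=O)C(F)(F)F
Why: Proposed new method: MeLi attacks silicon and releases the configurationally stable lithium aldehyde enolate, whose hard oxygen (attack through carbon would build a quaternary centre) adds to the sulfur of the cationic sulfuryl-transfer salt with loss of 1,2-dimethylimidazole, giving the neutral mixed sulfate diester with the (Z)-geometry retained; the closest known reaction types are sulfation of alkoxides and phenoxides with the same imidazolium salts and O-sulfonylation of enolates by N-sulfonyl transfer reagents (enol triflate formation).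

Step 6
Reactants: 13 linear (Z)-enol 2,2,2-trichloroethyl sulfate
Product: 14 linear benzoquinone (Z)-enol trichloroethyl sulfate
Conditions: (NH4)2Ce(NO3)6 (2.5 equiv), MeCN/H2O 3:1, 0 °C, 20 min
Reagents that add atoms: water O
Why: Oxidative demethylation of the 1,4-dimethoxyarene (aryl–oxygen cleavage by water) gives the benzoquinone, which removes the nucleophilic arene and ether oxygens before the cationic step, while isolated trisubstituted alkenes and the electron-poor enol sulfate diester are not oxidised.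

Step 7
Reactants: 14 linear benzoquinone (Z)-enol trichloroethyl sulfate
Product: 15 bicyclic benzoquinone (Z)-enol trichloroethyl sulfate
Conditions: chiral IDPi Brønsted acid (BINOL-derived imidodiphosphorimidate; the enantiomer that turns (3E,7E)-homofarnesol into (−)-ambrox; 5 mol %), (CF3)3COH/CHCl3, −30 °C, 0.02 M
Reagents that add atoms: none
Why: Proposed new method: the confined chiral acid protonates the terminal isopropylidene (least hindered, assisted by the neighbouring alkene) on one enantioface, the all-(E) triene then closes ring A and ring B in a chair–chair anti-addition cascade that fixes the trans ring fusion (5S,10S) and the equatorial side chain (9S) in one event, and because the next π-system is the strongly deactivated enol sulfate diester the C8 cation cannot propagate and loses the axial C7–H to the catalyst anion to give the Δ7 alkene and return the proton (the quinone and the C17=C18 alkene, which has no π-partner for assisted protonation, stay out); the closest known reaction type is the chiral-Brønsted-acid-catalysed, proton-initiated polyene cyclisation of (3E,7E)-homofarnesol to (−)-ambrox and the related Lewis-acid-assisted chiral-acid cyclisations of polyprenoids, which end by oxygen or arene capture instead of proton loss.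

Step 8
Reactants: 15 bicyclic benzoquinone (Z)-enol trichloroethyl sulfate
Product: 18 target CNP0476859.3, via hydroquinone trichloroethyl sulfate 16 (not isolated), via ammonium enol sulfate 17 (not isolated)
Conditions: Zn dust (10 equiv), HCO2NH4 (8 equiv), MeOH, rt; then cold 0.1 M HCl, n-BuOH/EtOAc extraction, 0 °C
Reagents that add atoms: none
Why: Zinc reduces the quinone to the hydroquinone and cleaves the trichloroethyl group by two-electron reductive β-elimination (loss of 1,1-dichloroethene), a near-neutral unmasking that leaves the (Z)-enol sulfate monoester, both alkenes and the three stereocentres untouched, and brief cold acidification gives the hydrogen sulfate as drawn.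

## Compound list

1 | 5-chloropent-1-yne | C#CCCCCl | starting material
2 | 2-(chloromethyl)-1,4-dimethoxybenzene (2,5-dimethoxybenzyl chloride) | COc1ccc(OC)c(CCl)c1 | starting material
3 | [(1E)-5-chloro-2-methylpent-1-en-1-yl]dimethylalumane | C[Al](C)/C=C(\C)CCCCl | intermediate
4 | 2-[(2E)-6-chloro-3-methylhex-2-en-1-yl]-1,4-dimethoxybenzene | COc1ccc(OC)c(C/C=C(\C)CCCCl)c1 | intermediate
5 | 2-bromoprop-2-en-1-ol | OCC(Br)=C | starting material
6 | [(2-bromoprop-2-en-1-yl)oxy]triethylsilane | C=C(Br)CO[Si](CC)(CC)CC | intermediate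
7 | [(4E)-6-(2,5-dimethoxyphenyl)-4-methylhex-4-en-1-yl]magnesium chloride | COc1ccc(OC)c(C/C=C(\C)CCC[Mg]Cl)c1 | intermediate
8 | {[(6E)-8-(2,5-dimethoxyphenyl)-6-methyl-2-methylideneoct-6-en-1-yl]oxy}triethylsilane | C=C(CO[Si](CC)(CC)CC)CCC/C(C)=C/Cc1cc(OC)ccc1OC | intermediate
9 | (2E,6E)-1-bromo-3,7,11-trimethyldodeca-2,6,10-triene ((E,E)-farnesyl bromide) | CC(C)=CCC/C(C)=C/CC/C(C)=C/CBr | starting material
10 | 1-lithio derivative of 8 (oxygen-chelated cis-siloxyallyllithium) | [Li]C(O[Si](CC)(CC)CC)C(=C)CCC/C(C)=C/Cc1cc(OC)ccc1OC | intermediate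
11 | (1Z,5E,9E)-2-[(4E)-6-(2,5-dimethoxyphenyl)-4-methylhex-4-en-1-yl]-6,10,14-trimethyl-1-(triethylsilyloxy)pentadeca-1,5,9,13-tetraene (O cis to the farnesyl-bearing CH2) | CC(C)=CCC/C(C)=C/CC/C(C)=C/CC/C(=C\O[Si](CC)(CC)CC)CCC/C(C)=C/Cc1cc(OC)ccc1OC | intermediate
12 | lithium (1Z)-enolate corresponding to 11 | CC(C)=CCC/C(C)=C/CC/C(C)=C/CC/C(=C\O[Li])CCC/C(C)=C/Cc1cc(OC)ccc1OC | intermediate
13 | (1Z,5E,9E)-2-[(4E)-6-(2,5-dimethoxyphenyl)-4-methylhex-4-en-1-yl]-6,10,14-trimethylpentadeca-1,5,9,13-tetraen-1-yl 2,2,2-trichloroethyl sulfate | CC(C)=CCC/C(C)=C/CC/C(C)=C/CC/C(=C\OS(=O)(=O)OCC(Cl)(Cl)Cl)CCC/C(C)=C/Cc1cc(OC)ccc1OC | intermediate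
14 | (1Z,5E,9E)-2-[(4E)-6-(3,6-dioxocyclohexa-1,4-dien-1-yl)-4-methylhex-4-en-1-yl]-6,10,14-trimethylpentadeca-1,5,9,13-tetraen-1-yl 2,2,2-trichloroethyl sulfate | CC(C)=CCC/C(C)=C/CC/C(C)=C/CC/C(=C\OS(=O)(=O)OCC(Cl)(Cl)Cl)CCC/C(C)=C/CC1=CC(=O)C=CC1=O | intermediate
15 | (1Z,6E)-8-(3,6-dioxocyclohexa-1,4-dien-1-yl)-6-methyl-2-{2-[(1S,4aS,8aS)-2,5,5,8a-tetramethyl-1,4,4a,5,6,7,8,8a-octahydronaphthalen-1-yl]ethyl}octa-1,6-dien-1-yl 2,2,2-trichloroethyl sulfate | CC1=CC[C@H]2C(C)(C)CCC[C@]2(C)[C@H]1CC/C(=C\OS(=O)(=O)OCC(Cl)(Cl)Cl)CCC/C(C)=C/CC1=CC(=O)C=CC1=O | intermediate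
16 | hydroquinone analogue of 15 (2,5-dihydroxyphenyl in place of the quinone; trichloroethyl sulfate intact) | CC1=CC[C@H]2C(C)(C)CCC[C@]2(C)[C@H]1CC/C(=C\OS(=O)(=O)OCC(Cl)(Cl)Cl)CCC/C(C)=C/Cc1cc(O)ccc1O | intermediate
17 | ammonium salt of the target enol sulfate | CC1=CC[C@H]2C(C)(C)CCC[C@]2(C)[C@H]1CC/C(=C\OS(=O)(=O)[O-])CCC/C(C)=C/Cc1cc(O)ccc1O.[NH4+] | intermediate
18 | (1Z,6E)-8-(2,5-dihydroxyphenyl)-6-methyl-2-{2-[(1S,4aS,8aS)-2,5,5,8a-tetramethyl-1,4,4a,5,6,7,8,8a-octahydronaphthalen-1-yl]ethyl}octa-1,6-dien-1-yl hydrogen sulfate (CNP0476859.3) | CC1=CC[C@H]2C(C)(C)CCC[C@]2(C)[C@H]1CC/C(=C\OS(=O)(=O)O)CCC/C(C)=C/Cc1cc(O)ccc1O | target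

## Step count and risks

Total steps: 8. Longest linear sequence: 7 (steps 1, 3, 4, 5, 6, 7, 8); step 2 is a one-step side branch.

**Most likely to fail, first: step 7.** The whole-chain bicyclisation can go wrong by initiation at the wrong alkene, by proton loss to the Δ8(12) or Δ8 isomers instead of Δ7, or by insufficient enantiomeric ratio. The fallback forms the rings first on a small substrate and joins the halves by carbometalation; it sets out from 4 and returns at 15. Commercial (3E,7E)-homofarnesol F1 is brominated (CBr4, PPh3) to (3E,7E)-homofarnesyl bromide F2. F2 is cyclised with the same chiral acid to the bicyclic bromide F3; olefin isomers are removed on AgNO3-impregnated silica at this cheap stage. From 4, LiC≡CH·H2NCH2CH2NH2 in DMSO gives the terminal alkyne F4. Magnesium turns F3 into the Grignard reagent F5, and CuBr·SMe2 gives the alkylcopper F6, which adds syn across F4 to the (Z)-alkenylcopper F7 (the side-chain carbon and copper end up cis). t-BuOOLi oxygenates the C–Cu bond with retention to the copper enolate F8 (monovalent copper). The sulfuryl-transfer salt of step 5 then gives the bicyclic dimethoxyarene trichloroethyl sulfate F9, and (NH4)2Ce(NO3)6 as in step 6 converts F9 into 15.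

**Second: step 4.** s-BuLi may also remove a proton from the benzylic-allylic CH2, and some α-alkylation is possible. The fallback generates the same type of siloxyallyl anion without any strong base; it sets out from 8 and returns at 12. Bu4NF cleaves 8 to the allylic alcohol F10, and MnO2 oxidises it to the 2-substituted acrolein F11. PhMe2SiLi adds 1,2 to give the α-silyl lithium alkoxide F12. In THF/HMPA this undergoes Brook rearrangement to the siloxyallyllithium F13, which is alkylated at its γ-carbon by 9 to the (Z)-dimethylphenylsilyl enol ether F14. MeLi cleaves F14 to the enolate 12.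

**Third: step 5.** O-sulfurylation of the enolate is unprecedented; attack at the acidic imidazolium positions or at carbon would lower the yield. The fallback carries a classical enol ester through the cyclisation and sulfates afterwards; it sets out from 12 and returns at 17. Ac2O traps 12 as the (Z)-enol acetate F15. The bicyclisation of step 7 is run on F15, with the arene still as its dimethyl ether, to give the bicyclic enol acetate F16. MeLi (2 equiv) regenerates the enolate as the bicyclic lithium enolate F17, and SO3·NMe3 sulfates it on oxygen to the lithium enol sulfate F18. (NH4)2Ce(NO3)6 followed by ammonium exchange gives the quinone ammonium enol sulfate F19. Zn/HCO2NH4 reduces the quinone to 17, which is acidified as in step 8.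

## Further compounds

F1 | step 7 | (3E,7E)-4,8,12-trimethyltrideca-3,7,11-trien-1-ol (homofarnesol) | CC(C)=CCC/C(C)=C/CC/C(C)=C/CCO
F2 | step 7 | (3E,7E)-1-bromo-4,8,12-trimethyltrideca-3,7,11-triene | CC(C)=CCC/C(C)=C/CC/C(C)=C/CCBr
F3 | step 7 | (1S,4aS,8aS)-1-(2-bromoethyl)-2,5,5,8a-tetramethyl-1,4,4a,5,6,7,8,8a-octahydronaphthalene | CC1=CC[C@H]2C(C)(C)CCC[C@]2(C)[C@H]1CCBr
F4 | step 7 | 1,4-dimethoxy-2-[(2E)-3-methyloct-2-en-7-yn-1-yl]benzene | C#CCCC/C(C)=C/Cc1cc(OC)ccc1OC
F5 | step 7 | Grignard reagent of F3 | CC1=CC[C@H]2C(C)(C)CCC[C@]2(C)[C@H]1CC[Mg]Br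
F6 | step 7 | alkylcopper from F5 (monovalent copper) | CC1=CC[C@H]2C(C)(C)CCC[C@]2(C)[C@H]1CC[Cu]
F7 | step 7 | (Z)-alkenylcopper from syn-addition of F6 to F4 | CC1=CC[C@H]2C(C)(C)CCC[C@]2(C)[C@H]1CC/C(=C\[Cu])CCC/C(C)=C/Cc1cc(OC)ccc1OC
F8 | step 7 | copper (Z)-enolate from oxygenation of F7 | CC1=CC[C@H]2C(C)(C)CCC[C@]2(C)[C@H]1CC/C(=C\O[Cu])CCC/C(C)=C/Cc1cc(OC)ccc1OC
F9 | step 7 | bicyclic 2,5-dimethoxyphenyl (Z)-enol 2,2,2-trichloroethyl sulfate (dimethyl ether of 16) | CC1=CC[C@H]2C(C)(C)CCC[C@]2(C)[C@H]1CC/C(=C\OS(=O)(=O)OCC(Cl)(Cl)Cl)CCC/C(C)=C/Cc1cc(OC)ccc1OC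
F10 | step 4 | (6E)-8-(2,5-dimethoxyphenyl)-6-methyl-2-methylideneoct-6-en-1-ol | C=C(CO)CCC/C(C)=C/Cc1cc(OC)ccc1OC
F11 | step 4 | (6E)-8-(2,5-dimethoxyphenyl)-6-methyl-2-methylideneoct-6-enal | C=C(C=O)CCC/C(C)=C/Cc1cc(OC)ccc1OC
F12 | step 4 | lithium alkoxide of the 1-(dimethylphenylsilyl) allylic alcohol from F11 | [Li]OC([Si](C)(C)c1ccccc1)C(=C)CCC/C(C)=C/Cc1cc(OC)ccc1OC
F13 | step 4 | 1-(dimethylphenylsiloxy)allyllithium from Brook rearrangement of F12 | [Li]C(O[Si](C)(C)c1ccccc1)C(=C)CCC/C(C)=C/Cc1cc(OC)ccc1OC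
F14 | step 4 | linear (Z)-dimethylphenylsilyl enol ether (silyl analogue of 11) | CC(C)=CCC/C(C)=C/CC/C(C)=C/CC/C(=C\O[Si](C)(C)c1ccccc1)CCC/C(C)=C/Cc1cc(OC)ccc1OC
F15 | step 5 | linear (Z)-enol acetate (acetate analogue of 13) | CC(C)=CCC/C(C)=C/CC/C(C)=C/CC/C(=C\OC(C)=O)CCC/C(C)=C/Cc1cc(OC)ccc1OC
F16 | step 5 | bicyclic 2,5-dimethoxyphenyl (Z)-enol acetate | CC1=CC[C@H]2C(C)(C)CCC[C@]2(C)[C@H]1CC/C(=C\OC(C)=O)CCC/C(C)=C/Cc1cc(OC)ccc1OC
F17 | step 5 | bicyclic 2,5-dimethoxyphenyl lithium (Z)-enolate | CC1=CC[C@H]2C(C)(C)CCC[C@]2(C)[C@H]1CC/C(=C\O[Li])CCC/C(C)=C/Cc1cc(OC)ccc1OC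
F18 | step 5 | lithium salt of the bicyclic 2,5-dimethoxyphenyl (Z)-enol sulfate | CC1=CC[C@H]2C(C)(C)CCC[C@]2(C)[C@H]1CC/C(=C\OS(=O)(=O)[O-])CCC/C(C)=C/Cc1cc(OC)ccc1OC.[Li+]
F19 | step 5 | ammonium salt of the bicyclic benzoquinone (Z)-enol sulfate | CC1=CC[C@H]2C(C)(C)CCC[C@]2(C)[C@H]1CC/C(=C\OS(=O)(=O)[O-])CCC/C(C)=C/CC1=CC(=O)C=CC1=O.[NH4+]
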